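**Retrosynthetic overview**
- The target, (2R,8S)-8-hydroxy-1-(3-hydroxy-5-methoxyphenyl)tridecan-2-yl acetate, comes from a benzyl-protected (6E,8S)-allylic alcohol by one hydrogenation that saturates C6=C7 and frees the phenol.
- The C8 carbinol comes from CBS reduction of a (6E)-en-8-one, itself the dehydration product of a β-hydroxy ketone.
- Key disconnection C6–C7: intermolecular boron aldol of heptan-2-one (C7–C13) with a C1–C6 aldehyde that already carries the C2 acetate.
- The aldehyde comes from two Cu-catalysed Grignard epoxide openings on (S)-epichlorohydrin (aryl–C1, then C3–C4); C2 is taken from the chiral pool.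
- No ring of the target is built: the benzene ring is bought. The only rings made are a transient oxirane and a dioxolane bought as a mask for the aldehyde.

**Route**

Step 1
Reactants: 1 3-bromo-5-methoxyphenol
Product: 2 1-(benzyloxy)-3-bromo-5-methoxybenzene
Conditions: BnBr, K2CO3, DMF, rt
Reagents that add atoms: benzyl bromide, BrCc1ccccc1
Why: Williamson ether synthesis of the phenoxide gives an aryl benzyl ether that survives the Grignard, boron enolate, mesylation and borane steps and is removed by hydrogenolysis in the last step.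

Step 2
Reactants: 2 1-(benzyloxy)-3-bromo-5-methoxybenzene; 3 (S)-epichlorohydrin
Product: 5 (S)-1-[3-(benzyloxy)-5-methoxyphenyl]-3-chloropropan-2-ol, via aryl Grignard reagent 4 (not isolated)
Conditions: Mg, THF, 50 °C; then CuI (10 mol%), 3, −40 → −10 °C; sat. aq. NH4Cl
Reagents that add atoms: none
Why: Grignard formation followed by CuI-catalysed SN2 opening of the epoxide at its unsubstituted carbon is much faster than chloride displacement, and the stereocentre (future C2) is bought with 3 and no bond to it is touched.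

Step 3
Reactants: 5 (S)-1-[3-(benzyloxy)-5-methoxyphenyl]-3-chloropropan-2-ol
Product: 6 (S)-2-[3-(benzyloxy)-5-methoxybenzyl]oxirane
Conditions: NaOH (2 M aq.), THF, 0 °C → rt
Reagents that add atoms: none
Why: Intramolecular Williamson etherification (SN2 at CH2Cl) closes the oxirane, and because displacement occurs at the CH2 carbon the carbinol configuration is retained.

Step 4
Reactants: 6 (S)-2-[3-(benzyloxy)-5-methoxybenzyl]oxirane; 7 2-(2-bromoethyl)-1,3-dioxolane
Product: 9 (R)-1-[3-(benzyloxy)-5-methoxyphenyl]-5-(1,3-dioxolan-2-yl)pentan-2-ol, via acetal Grignard reagent 8 (not isolated)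
Conditions: 7, Mg, THF, 25–30 °C; then CuI (10 mol%), 6, −30 → 0 °C; sat. aq. NH4Cl
Reagents that add atoms: none
Why: Cu-catalysed Grignard opening of the monosubstituted epoxide at its CH2 carbon attaches C4–C6 with the aldehyde masked as a dioxolane, and C2 is untouched (the descriptor changes from S to R only through the CIP priorities).

Step 5
Reactants: 9 (R)-1-[3-(benzyloxy)-5-methoxyphenyl]-5-(1,3-dioxolan-2-yl)pentan-2-ol
Product: 10 (R)-1-[3-(benzyloxy)-5-methoxyphenyl]-5-(1,3-dioxolan-2-yl)pentan-2-yl acetate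
Conditions: Ac2O, DMAP (5 mol%), pyridine, rt
Reagents that add atoms: acetic anhydride, CC(=O)OC(C)=O
Why: DMAP-catalysed O-acylation installs the target's acetate with retention while C2–OH is the only hydroxyl, so it never has to be told apart from C8–OH and cannot later add to the enone in an oxa-Michael cyclisation.

Step 6
Reactants: 10 (R)-1-[3-(benzyloxy)-5-methoxyphenyl]-5-(1,3-dioxolan-2-yl)pentan-2-yl acetate
Product: 11 (R)-1-[3-(benzyloxy)-5-methoxyphenyl]-6-oxohexan-2-yl acetate
Conditions: 1 M aq. HCl, THF, rt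
Reagents that add atoms: water, O
Why: Acid-catalysed acetal hydrolysis unmasks the aldehyde, while the secondary acetate and the benzyl ether are inert to dilute acid at room temperature.

Step 7
Reactants: 11 (R)-1-[3-(benzyloxy)-5-methoxyphenyl]-6-oxohexan-2-yl acetate; 12 heptan-2-one
Product: 15 (2R)-1-[3-(benzyloxy)-5-methoxyphenyl]-6-hydroxy-8-oxotridecan-2-yl acetate (C6 epimer mixture), via dicyclohexylboron enolate 13 (not isolated), via boron aldolate 14 (not isolated)
Conditions: 12, (c-C6H11)2BCl, Et3N, Et2O, −78 → 0 °C; then 11, −78 → −20 °C; then MeOH, pH 7 buffer (NaH2PO4/Na2HPO4), 30% H2O2, 0 °C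
Reagents that add atoms: none
Why: In this directed boron aldol addition (c-C6H11)2BCl/Et3N enolises the methyl ketone on the methyl side only and the enol borinate adds to the aldehyde through a Zimmerman–Traxler transition state to forge C6–C7 without touching the acetate; the new C6 carbinol centre forms unselectively and is erased in step 8.

Step 8
Reactants: 15 (2R)-1-[3-(benzyloxy)-5-methoxyphenyl]-6-hydroxy-8-oxotridecan-2-yl acetate (C6 epimer mixture)
Product: 17 (2R,6E)-1-[3-(benzyloxy)-5-methoxyphenyl]-8-oxotridec-6-en-2-yl acetate, via C6 mesylate 16 (not isolated)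
Conditions: MsCl, Et3N (4 equiv), CH2Cl2, 0 °C → rt
Reagents that add atoms: none
Why: Mesylation of the β-hydroxy ketone followed by E1cB elimination through the C7 enolate gives only the conjugated, thermodynamically favoured (E)-enone, and both C6 epimers converge.

Step 9
Reactants: 17 (2R,6E)-1-[3-(benzyloxy)-5-methoxyphenyl]-8-oxotridec-6-en-2-yl acetate
Product: 18 (2R,6E,8S)-1-[3-(benzyloxy)-5-methoxyphenyl]-8-hydroxytridec-6-en-2-yl acetate
Conditions: (R)-Me-CBS [(R)-1-methyl-3,3-diphenyltetrahydro-1H,3H-pyrrolo[1,2-c][1,3,2]oxazaborole] (20 mol%), catecholborane (1.8 equiv), toluene, −78 °C; MeOH, then aq. NaHCO3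
Reagents that add atoms: none
Why: In this Corey–Bakshi–Shibata reduction the alkenyl group acts as the large substituent and n-pentyl as the small one (as in prostaglandin ω-chain enones), so the (R)-catalyst delivers hydride 1,2 to the Re face of C8 and sets (8S), while catecholborane at −78 °C leaves the C=C bond and the acetate alone.

Step 10
Reactants: 18 (2R,6E,8S)-1-[3-(benzyloxy)-5-methoxyphenyl]-8-hydroxytridec-6-en-2-yl acetate
Product: 19 (2R,8S)-8-hydroxy-1-(3-hydroxy-5-methoxyphenyl)tridecan-2-yl acetate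
Conditions: H2 (1 atm), 10% Pd/C, EtOAc, rt
Reagents that add atoms: none
Why: Heterogeneous catalytic hydrogenation saturates the disubstituted alkene and hydrogenolyses the aryl benzyl ether in one operation, leaving the non-benzylic acetate, the methyl ether and both stereocentres unchanged.

**Compound list**
1 | 3-bromo-5-methoxyphenol | COc1cc(O)cc(Br)c1 | starting material
2 | 1-(benzyloxy)-3-bromo-5-methoxybenzene | COc1cc(Br)cc(OCc2ccccc2)c1 | intermediate
3 | (S)-epichlorohydrin [(S)-2-(chloromethyl)oxirane] | ClC[C@@H]1CO1 | starting material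
4 | [3-(benzyloxy)-5-methoxyphenyl]magnesium bromide | COc1cc([Mg]Br)cc(OCc2ccccc2)c1 | intermediate
5 | (S)-1-[3-(benzyloxy)-5-methoxyphenyl]-3-chloropropan-2-ol | ClC[C@@H](O)Cc1cc(OC)cc(OCc2ccccc2)c1 | intermediate
6 | (S)-2-[3-(benzyloxy)-5-methoxybenzyl]oxirane | C1[C@H](Cc2cc(OC)cc(OCc3ccccc3)c2)O1 | intermediate
7 | 2-(2-bromoethyl)-1,3-dioxolane | BrCCC1OCCO1 | starting material
8 | [2-(1,3-dioxolan-2-yl)ethyl]magnesium bromide | Br[Mg]CCC1OCCO1 | intermediate
9 | (R)-1-[3-(benzyloxy)-5-methoxyphenyl]-5-(1,3-dioxolan-2-yl)pentan-2-ol | C1COC(CCC[C@H](Cc2cc(OC)cc(OCc3ccccc3)c2)O)O1 | intermediate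
10 | (R)-1-[3-(benzyloxy)-5-methoxyphenyl]-5-(1,3-dioxolan-2-yl)pentan-2-yl acetate | C1COC(CCC[C@H](Cc2cc(OC)cc(OCc3ccccc3)c2)OC(C)=O)O1 | intermediate
11 | (R)-1-[3-(benzyloxy)-5-methoxyphenyl]-6-oxohexan-2-yl acetate | O=CCCC[C@H](Cc1cc(OC)cc(OCc2ccccc2)c1)OC(C)=O | intermediate
12 | heptan-2-one | CCCCCC(C)=O | starting material
13 | dicyclohexyl(hept-1-en-2-yloxy)borane | C=C(CCCCC)OB(C1CCCCC1)C1CCCCC1 | intermediate
14 | (2R)-1-[3-(benzyloxy)-5-methoxyphenyl]-6-[(dicyclohexylboranyl)oxy]-8-oxotridecan-2-yl acetate (C6 epimer mixture) | CCCCCC(=O)CC(OB(C1CCCCC1)C2CCCCC2)CCC[C@H](Cc3cc(OC)cc(OCc4ccccc4)c3)OC(C)=O | intermediate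
15 | (2R)-1-[3-(benzyloxy)-5-methoxyphenyl]-6-hydroxy-8-oxotridecan-2-yl acetate (C6 epimer mixture) | CCCCCC(=O)CC(O)CCC[C@H](Cc1cc(OC)cc(OCc2ccccc2)c1)OC(C)=O | intermediate
16 | (2R)-1-[3-(benzyloxy)-5-methoxyphenyl]-6-[(methylsulfonyl)oxy]-8-oxotridecan-2-yl acetate (C6 epimer mixture) | CCCCCC(=O)CC(OS(C)(=O)=O)CCC[C@H](Cc1cc(OC)cc(OCc2ccccc2)c1)OC(C)=O | intermediate
17 | (2R,6E)-1-[3-(benzyloxy)-5-methoxyphenyl]-8-oxotridec-6-en-2-yl acetate | CCCCCC(=O)/C=C/CCC[C@H](Cc1cc(OC)cc(OCc2ccccc2)c1)OC(C)=O | intermediate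
18 | (2R,6E,8S)-1-[3-(benzyloxy)-5-methoxyphenyl]-8-hydroxytridec-6-en-2-yl acetate | CCCCC[C@H](O)/C=C/CCC[C@H](Cc1cc(OC)cc(OCc2ccccc2)c1)OC(C)=O | intermediate
19 | (2R,8S)-8-hydroxy-1-(3-hydroxy-5-methoxyphenyl)tridecan-2-yl acetate | CCCCC[C@H](O)CCCCC[C@H](Cc1cc(O)cc(OC)c1)OC(C)=O | target

**Step count**
Total steps: 10. Longest linear sequence: 10 steps (1 → 19); compounds 3, 7 and 12 enter as bought partners.

**Steps most likely to fail**

Step 7, the boron aldol. Incomplete enolisation of 12, or loss of the β-hydroxy ketone during the oxidative work-up, would stall the fragment union. The fallback is a Mukaiyama aldol that separates enolate formation from C–C bond formation. It sets out from 11, with 12 as before. Ketone 12 is converted with LiN(iPr)2 and Me3SiCl (THF, −78 °C) into the kinetic silyl enol ether trimethyl(hept-1-en-2-yloxy)silane F1, which is distilled free of its internal regioisomer. F1 is added to 11 activated by BF3·OEt2 (CH2Cl2, −78 °C) and reacts through an open transition state. Aqueous work-up gives aldol 15, where the fallback comes back to the route.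

Step 9, the CBS reduction. Alkenyl versus n-pentyl discrimination is typically about 90:10 to 95:5 at C8, and the (8R) epimer, remote from C2, cannot realistically be separated. The fallback takes C8 from the chiral pool. It sets out from 11. Wittig methylenation (Ph3PCH3Br, KN(SiMe3)2, THF, −78 → 0 °C) gives (R)-1-[3-(benzyloxy)-5-methoxyphenyl]hept-6-en-2-yl acetate F2. Olefin cross-metathesis of F2 with commercial (S)-oct-1-en-3-ol (3 equiv, second-generation Grubbs catalyst RuCl2(=CHPh)(PCy3)(H2IMes), CH2Cl2, 40 °C) is E-selective for this pairing and gives 18, where it comes back to the route.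

Step 10, the final hydrogenation. Pd-catalysed hydrogenation of a free allylic alcohol can partly isomerise it to the C8 ketone or hydrogenolyse the allylic C–O bond. The fallback separates the two reductions. It sets out from 18. Diimide generated from 2-nitrobenzenesulfonohydrazide and Et3N (CH2Cl2, rt) saturates only C6=C7 and gives (2R,8S)-1-[3-(benzyloxy)-5-methoxyphenyl]-8-hydroxytridecan-2-yl acetate F3. Hydrogenolysis of the benzyl ether of F3 (H2, 10% Pd/C, EtOAc, rt), now with no allylic alcohol present, gives 19, where it comes back to the route.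

**Further compounds**
F1 | step 7 | trimethyl(hept-1-en-2-yloxy)silane | C=C(CCCCC)O[Si](C)(C)C
F2 | step 9 | (R)-1-[3-(benzyloxy)-5-methoxyphenyl]hept-6-en-2-yl acetate | C=CCCC[C@H](Cc1cc(OC)cc(OCc2ccccc2)c1)OC(C)=O
F3 | step 10 | (2R,8S)-1-[3-(benzyloxy)-5-methoxyphenyl]-8-hydroxytridecan-2-yl acetate | CCCCC[C@H](O)CCCCC[C@H](Cc1cc(OC)cc(OCc2ccccc2)c1)OC(C)=O
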